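**Plan**
- Retrosynthesis: the C11–O aryl ether is cut first (umbelliferone plus a primary alcohol), then the C8 methylidene (from a C8 ketone), then both ring B bonds C6–C7 and C9–C10 together in a [3+3] sense.
- Enabling feature: ring B carries only the exocyclic methylene at C8, flanked by C7 and C9(–C11). This is a disguised acetoacetate (C7 γ-carbon, C8 carbonyl, C9 α-carbon, C11 ester carbon). C6–C5–C10 of ring A is an allyl cation with a primary (C6) and a tertiary, methyl-bearing (C10) terminus.
- Forward: ring A is built first from 2-methylcyclohexane-1,3-dione (steps 1–8), ring B is annulated onto it in one flask (step 9), then methylenation, hydride reduction and etherification follow (steps 10–12).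
- Stereochemistry: C3 and C4 come from enzymatic desymmetrisation of a prochiral 2,2-disubstituted dione. C5 and C10 are relayed from C4 in the protonation and ring closure (chair, trans-decalin). C9 equilibrates to the equatorial ester.

Key step: step 9

Remark: drimane numbering is used for the decalin carbons (C3 carbinol, C4 quaternary, C5/C10 ring fusion, C8 methylidene-bearing, C9 bearing C11H2O); diene 10 is taken as commercially available.

**Step 1**
Reactants: 1 2-methylcyclohexane-1,3-dione
Product: 2 2-(hydroxymethyl)-2-methylcyclohexane-1,3-dione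
Conditions: 37% aq. HCHO (3 equiv), H2O, 23 °C
Reagents that add atoms: formaldehyde C=O
Why: Aldol addition of the acidic dione enol to formaldehyde should give the C-hydroxymethyl adduct, the 2-methyl group blocks dehydration, and the new quaternary carbon (future C4) is still prochiral.

**Step 2**
Reactants: 2 2-(hydroxymethyl)-2-methylcyclohexane-1,3-dione
Product: 3 (2R,3R)-3-hydroxy-2-(hydroxymethyl)-2-methylcyclohexan-1-one (hydroxyl cis to CH2OH)
Conditions: (R)-selective ketoreductase (NADPH-dependent alcohol dehydrogenase, chosen from a screening panel), NADP+ (cat.), i-PrOH, KH2PO4/K2HPO4 buffer pH 7, 30 °C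
Reagents that add atoms: none
Why: Enzymatic desymmetrisation (ketoreductase class) should reduce one of the two enantiotopic carbonyl groups on one face, which sets the carbinol centre (future C3) and with it the quaternary centre (future C4), as known for enzymatic mono-reduction of 2,2-disubstituted cyclohexane-1,3-diones.

**Step 3**
Reactants: 3 (2R,3R)-3-hydroxy-2-(hydroxymethyl)-2-methylcyclohexan-1-one
Product: 4 (1R,2R)-2-methyl-3-oxo-2-[(pivaloyloxy)methyl]cyclohexyl pivalate
Conditions: PivCl, pyridine, DMAP (cat.), CH2Cl2, 0 → 40 °C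
Reagents that add atoms: pivaloyl chloride CC(C)(C)C(Cl)=O
Why: DMAP-catalysed acylation of both hydroxyls should give hindered, non-participating pivalates that tolerate the enolate steps, the Lewis acid step and the ylide.

**Step 4**
Reactants: 4 (1R,2R)-2-methyl-3-oxo-2-[(pivaloyloxy)methyl]cyclohexyl pivalate
Product: 5 (1R,2R,4RS)-2,4-dimethyl-3-oxo-2-[(pivaloyloxy)methyl]cyclohexyl pivalate (both epimers at the new methine are used)
Conditions: LiN(i-Pr)2, THF, −78 °C; MeI, −78 → −20 °C
Reagents that add atoms: iodomethane CI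
Why: Enolate alkylation can take place only at the single enolisable α-carbon (the other one is quaternary), and the configuration of the new methine is irrelevant because it becomes sp2 in step 5.

**Step 5**
Reactants: 5 (1R,2R,4RS)-2,4-dimethyl-3-oxo-2-[(pivaloyloxy)methyl]cyclohexyl pivalate
Product: 6 (1R,2R)-2,4-dimethyl-2-[(pivaloyloxy)methyl]-3-(trifluoromethanesulfonyloxy)cyclohex-3-en-1-yl pivalate
Conditions: KN(SiMe3)2, THF, −78 → −20 °C; PhNTf2, −78 → 0 °C
Reagents that add atoms: N-phenylbis(trifluoromethanesulfonimide) O=S(=O)(N(c1ccccc1)S(=O)(=O)C(F)(F)F)C(F)(F)F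
Why: Enolisation toward the only α-hydrogen followed by O-sulfonylation (enol triflate formation) should fix the tetrasubstituted double bond between the future C5 and C10.

**Step 6**
Reactants: 6 (1R,2R)-2,4-dimethyl-2-[(pivaloyloxy)methyl]-3-(trifluoromethanesulfonyloxy)cyclohex-3-en-1-yl pivalate
Product: 7 (1R,2R)-3-formyl-2,4-dimethyl-2-[(pivaloyloxy)methyl]cyclohex-3-en-1-yl pivalate
Conditions: Pd(PPh3)4 (5 mol %), CO (3 atm), Bu3SnH (slow addition), LiCl, THF, 55 °C
Reagents that add atoms: carbon monoxide [C-]#[O+]
Why: Carbonylative Stille-type formylation (oxidative addition of the vinyl triflate to zerovalent palladium, CO insertion, hydride transfer from Bu3SnH to the acyl-palladium) should give the enal and add the C6 carbon without touching the pivalates.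

**Step 7**
Reactants: 7 (1R,2R)-3-formyl-2,4-dimethyl-2-[(pivaloyloxy)methyl]cyclohex-3-en-1-yl pivalate
Product: 8 (1R,2R)-3-(hydroxymethyl)-2,4-dimethyl-2-[(pivaloyloxy)methyl]cyclohex-3-en-1-yl pivalate
Conditions: NaBH4, CeCl3·7H2O, MeOH, 0 °C
Reagents that add atoms: none
Why: Luche reduction should reduce the hindered conjugated aldehyde 1,2-selectively to the primary allylic alcohol and leave the pivalates intact.

**Step 8**
Reactants: 8 (1R,2R)-3-(hydroxymethyl)-2,4-dimethyl-2-[(pivaloyloxy)methyl]cyclohex-3-en-1-yl pivalate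
Product: 9 (1R,2R)-3-(acetoxymethyl)-2,4-dimethyl-2-[(pivaloyloxy)methyl]cyclohex-3-en-1-yl pivalate
Conditions: Ac2O, pyridine, DMAP (cat.), CH2Cl2, 0 °C
Reagents that add atoms: acetic anhydride CC(=O)OC(C)=O
Why: Acylation of the primary allylic alcohol installs acetate as the ionisable leaving group for the allyl cation.

**Step 9**
Reactants: 9 (1R,2R)-3-(acetoxymethyl)-2,4-dimethyl-2-[(pivaloyloxy)methyl]cyclohex-3-en-1-yl pivalate; 10 1-methoxy-1,3-bis(trimethylsilyloxy)buta-1,3-diene
Product: 12 methyl (1S,4aS,5R,6R,8aR)-5,8a-dimethyl-2-oxo-6-(pivaloyloxy)-5-[(pivaloyloxy)methyl]decahydronaphthalene-1-carboxylate, via monocyclic keto ester 11 (not isolated)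
Conditions: SnCl4 (2.5 equiv), CH2Cl2, −78 °C; then H2O (1.5 equiv, as water-saturated CH2Cl2), −78 → 23 °C
Reagents that add atoms: none
Why: Proposed new method: SnCl4 ionises the allylic acetate of 9 to the C6–C5–C10 allyl cation, the terminal (γ) carbon of dienol ether 10 captures it at the unhindered C6 terminus (C6–C7 bond), and after water has released the SnCl4-bound β-keto ester 11 its acidified enol protonates the tetrasubstituted C5=C10 alkene and C9 closes onto the tertiary C10 cation (C9–C10 bond), a cationic [3+3] annulation of a 1,3-dielectrophile with a 1,3-dinucleophile. The closest known reaction types are the Lewis-acid SN1 alkylation of silyl enol ethers by allylic acetates, with the γ-selectivity typical of 1,3-bis(silyloxy)dienes, and the SnCl4-mediated cyclisation of δ,ε-unsaturated β-keto esters onto alkenes, which is established for the 2,6,6-trimethylcyclohexenyl analogue of 11; the two have not been merged in one flask on this substrate class. Ring B closes in a 6-endo mode (both former alkene carbons inside the new ring) through a chair-like transition state with the keto ester chain equatorial on C5. C5 is set by protonation anti to the pseudoaxial CH2OPiv group on the neighbouring quaternary C4 in the half-chair that keeps the C3 pivalate equatorial, C10 by attack of C9 (trans-decalin, axial methyl cis to CH2OPiv), and C9 by equilibration of the β-keto ester to the equatorial ester. The step needs γ- over α-attack of the dinucleophile (inherent to 10), attack at the primary and not the tertiary end of the cation (steric), C- over O-cyclisation (O-alkylation by a tertiary cation is reversible under SnCl4) and one face of ring A (the conformational bias just described, which is modest, so the diastereomeric trans-decalin may have to be separated here; the pivalates do not participate, unlike ether protecting groups).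

**Step 10**
Reactants: 12 methyl (1S,4aS,5R,6R,8aR)-5,8a-dimethyl-2-oxo-6-(pivaloyloxy)-5-[(pivaloyloxy)methyl]decahydronaphthalene-1-carboxylate
Product: 13 methyl (1R,4aS,5R,6R,8aR)-5,8a-dimethyl-2-methylidene-6-(pivaloyloxy)-5-[(pivaloyloxy)methyl]decahydronaphthalene-1-carboxylate
Conditions: Ph3PCH3Br, KN(SiMe3)2, toluene, 0 → 80 °C
Reagents that add atoms: methyltriphenylphosphonium bromide C[P+](c1ccccc1)(c1ccccc1)c1ccccc1.[Br-]
Why: Wittig methylenation of the C8 ketone with excess alkoxide-free ylide should give the exocyclic alkene, as done on related 2-oxodecalin-1-carboxylates, and the equatorial C9 ester remains the thermodynamic epimer.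

**Step 11**
Reactants: 13 methyl (1R,4aS,5R,6R,8aR)-5,8a-dimethyl-2-methylidene-6-(pivaloyloxy)-5-[(pivaloyloxy)methyl]decahydronaphthalene-1-carboxylate
Product: 14 (1R,2R,4aR,5R,8aS)-1,5-bis(hydroxymethyl)-1,4a-dimethyl-6-methylidenedecahydronaphthalen-2-ol
Conditions: LiAlH4, THF, 0 → 23 °C
Reagents that add atoms: none
Why: Hydride reduction of esters with LiAlH4 should turn the methyl ester into the C11 primary alcohol and cleave both pivalates in the same operation without touching the 1,1-disubstituted alkene.

**Step 12**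
Reactants: 14 (1R,2R,4aR,5R,8aS)-1,5-bis(hydroxymethyl)-1,4a-dimethyl-6-methylidenedecahydronaphthalen-2-ol; 15 7-hydroxy-2H-chromen-2-one (umbelliferone)
Product: 16 7-{[(1R,4aS,5R,6R,8aR)-6-hydroxy-5-(hydroxymethyl)-5,8a-dimethyl-2-methylidenedecahydronaphthalen-1-yl]methoxy}-2H-chromen-2-one
Conditions: PPh3, DIAD, THF, 0 → 23 °C
Reagents that add atoms: none
Why: Mitsunobu etherification with the acidic phenol should occur by SN2 at C11 only, because the C4 hydroxymethyl is neopentyl and axial and the C3 carbinol is secondary and flanked by the quaternary centre, so no stereocentre is touched.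

**Compound list**
1 | 2-methylcyclohexane-1,3-dione | CC1C(=O)CCCC1=O | starting material
2 | 2-(hydroxymethyl)-2-methylcyclohexane-1,3-dione | CC1(CO)C(=O)CCCC1=O | intermediate
3 | (2R,3R)-3-hydroxy-2-(hydroxymethyl)-2-methylcyclohexan-1-one | O=C1[C@](C)(CO)[C@H](O)CCC1 | intermediate
4 | (1R,2R)-2-methyl-3-oxo-2-[(pivaloyloxy)methyl]cyclohexyl pivalate | O=C1[C@](C)(COC(=O)C(C)(C)C)[C@H](OC(=O)C(C)(C)C)CCC1 | intermediate
5 | (1R,2R,4RS)-2,4-dimethyl-3-oxo-2-[(pivaloyloxy)methyl]cyclohexyl pivalate | O=C1[C@](C)(COC(=O)C(C)(C)C)[C@H](OC(=O)C(C)(C)C)CCC1C | intermediate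
6 | (1R,2R)-2,4-dimethyl-2-[(pivaloyloxy)methyl]-3-(trifluoromethanesulfonyloxy)cyclohex-3-en-1-yl pivalate | CC1=C(OS(=O)(=O)C(F)(F)F)[C@](C)(COC(=O)C(C)(C)C)[C@H](OC(=O)C(C)(C)C)CC1 | intermediate
7 | (1R,2R)-3-formyl-2,4-dimethyl-2-[(pivaloyloxy)methyl]cyclohex-3-en-1-yl pivalate | CC1=C(C=O)[C@](C)(COC(=O)C(C)(C)C)[C@H](OC(=O)C(C)(C)C)CC1 | intermediate
8 | (1R,2R)-3-(hydroxymethyl)-2,4-dimethyl-2-[(pivaloyloxy)methyl]cyclohex-3-en-1-yl pivalate | CC1=C(CO)[C@](C)(COC(=O)C(C)(C)C)[C@H](OC(=O)C(C)(C)C)CC1 | intermediate
9 | (1R,2R)-3-(acetoxymethyl)-2,4-dimethyl-2-[(pivaloyloxy)methyl]cyclohex-3-en-1-yl pivalate | CC1=C(COC(C)=O)[C@](C)(COC(=O)C(C)(C)C)[C@H](OC(=O)C(C)(C)C)CC1 | intermediate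
10 | 1-methoxy-1,3-bis(trimethylsilyloxy)buta-1,3-diene | COC(O[Si](C)(C)C)=CC(=C)O[Si](C)(C)C | starting material
11 | methyl 5-{(5R,6R)-2,6-dimethyl-5-(pivaloyloxy)-6-[(pivaloyloxy)methyl]cyclohex-1-en-1-yl}-3-oxopentanoate | CC1=C(CCC(=O)CC(=O)OC)[C@](C)(COC(=O)C(C)(C)C)[C@H](OC(=O)C(C)(C)C)CC1 | intermediate
12 | methyl (1S,4aS,5R,6R,8aR)-5,8a-dimethyl-2-oxo-6-(pivaloyloxy)-5-[(pivaloyloxy)methyl]decahydronaphthalene-1-carboxylate | O=C1CC[C@@H]2[C@](C)(COC(=O)C(C)(C)C)[C@H](OC(=O)C(C)(C)C)CC[C@@]2(C)[C@@H]1C(=O)OC | intermediate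
13 | methyl (1R,4aS,5R,6R,8aR)-5,8a-dimethyl-2-methylidene-6-(pivaloyloxy)-5-[(pivaloyloxy)methyl]decahydronaphthalene-1-carboxylate | C=C1CC[C@@H]2[C@](C)(COC(=O)C(C)(C)C)[C@H](OC(=O)C(C)(C)C)CC[C@@]2(C)[C@@H]1C(=O)OC | intermediate
14 | (1R,2R,4aR,5R,8aS)-1,5-bis(hydroxymethyl)-1,4a-dimethyl-6-methylidenedecahydronaphthalen-2-ol | C=C1CC[C@@H]2[C@](C)(CO)[C@H](O)CC[C@@]2(C)[C@@H]1CO | intermediate
15 | 7-hydroxy-2H-chromen-2-one (umbelliferone) | Oc1ccc2ccc(=O)oc2c1 | starting material
16 | 7-{[(1R,4aS,5R,6R,8aR)-6-hydroxy-5-(hydroxymethyl)-5,8a-dimethyl-2-methylidenedecahydronaphthalen-1-yl]methoxy}-2H-chromen-2-one | C=C1CC[C@@H]2[C@](C)(CO)[C@H](O)CC[C@@]2(C)[C@@H]1COc1ccc2ccc(=O)oc2c1 | target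

**Step count**
Total step count: 12. Longest linear sequence: 12 steps (from 1; 10 and 15 enter as purchased materials).

**Steps most likely to fail**

Step 9. The allyl cation may be lost to elimination before the C–C bond forms, or the proton relay for the ring closure may fail in the presence of the silyl species. The fallback separates the two bond formations and uses known chemistry. It sets out from 8: PBr3 (pyridine, Et2O, 0 °C) should give the primary allylic bromide (1R,2R)-3-(bromomethyl)-2,4-dimethyl-2-[(pivaloyloxy)methyl]cyclohex-3-en-1-yl pivalate F1. This alkylates the dianion of methyl acetoacetate (NaH, then n-BuLi, THF, 0 °C) at the γ-carbon to give keto ester 11, now isolated. SnCl4 in water-saturated CH2Cl2 then closes ring B by the established cyclisation of δ,ε-unsaturated β-keto esters, and the route is rejoined at 12. This fallback does not remove the facial-selectivity risk of the ring closure.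

Step 12. The phosphonium intermediate may be sequestered by the free 1,3-diol, or site selectivity among the three hydroxyls may be lost. The fallback sets out from 14: 2,2-dimethoxypropane and PPTS (CH2Cl2, 23 °C) should close the six-membered acetonide over the C3 hydroxyl and the C4 hydroxymethyl only, giving the acetonide of 14 with free C11 alcohol F2. Mitsunobu coupling with 15 then meets a single hydroxyl and should give the acetonide of the target F3. 80% aq. AcOH at 23 °C removes the acetonide without isomerising the exocyclic alkene, and the route ends at 16.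

Step 2. The enzyme may discriminate poorly between the two enantiotopic carbonyl groups, or the hydroxymethyl adduct may lose formaldehyde by retro-aldol reaction in buffer. The fallback sets out from 2: PivCl and pyridine (CH2Cl2, 0 °C) should give (1-methyl-2,6-dioxocyclohexyl)methyl pivalate F4, which can no longer undergo retro-aldol cleavage. Corey–Bakshi–Shibata reduction with (S)-2-methyl-CBS-oxazaborolidine and BH3·SMe2 (THF, −30 °C), with hydride delivery anti to the larger CH2OPiv group, should give [(1R,2R)-2-hydroxy-1-methyl-6-oxocyclohexyl]methyl pivalate F5. Pivaloylation of the secondary hydroxyl (PivCl, DMAP, pyridine) rejoins the route at 4.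

**Further compounds**
F1 | step 9 | (1R,2R)-3-(bromomethyl)-2,4-dimethyl-2-[(pivaloyloxy)methyl]cyclohex-3-en-1-yl pivalate | CC1=C(CBr)[C@](C)(COC(=O)C(C)(C)C)[C@H](OC(=O)C(C)(C)C)CC1
F2 | step 12 | acetonide of 14 over the C3 hydroxyl and the C4 hydroxymethyl, free C11 alcohol | C=C1CC[C@@H]2[C@]3(C)COC(C)(C)O[C@@H]3CC[C@@]2(C)[C@@H]1CO
F3 | step 12 | acetonide of the target over the C3 hydroxyl and the C4 hydroxymethyl | C=C1CC[C@@H]2[C@]3(C)COC(C)(C)O[C@@H]3CC[C@@]2(C)[C@@H]1COc1ccc2ccc(=O)oc2c1
F4 | step 2 | (1-methyl-2,6-dioxocyclohexyl)methyl pivalate | CC1(COC(=O)C(C)(C)C)C(=O)CCCC1=O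
F5 | step 2 | [(1R,2R)-2-hydroxy-1-methyl-6-oxocyclohexyl]methyl pivalate | O=C1[C@](C)(COC(=O)C(C)(C)C)[C@H](O)CCC1
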